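2.00 min was the number I reckoned first: the flask's time multiplied by its substrate charge over the teal charge, which I call its teal clock.

| setting | green | teal | grey | flask |
|---|---|---|---|---|
| substrate | 0.025 M (fed, over 8.0 s) | 0.10 M (fed, over 8.0 s) | 0.050 M (fed, over 8.0 s) | 0.050 M (fed, over 8.0 s) |
| salt in the second phase | 1.8 equiv | 1.8 equiv | 0.90 equiv | 1.80 equiv |
| spent carrier | 2.5 mol% | 2.5 mol% | 2.5 mol% | 2.5 mol% |
| remark | run made earlier | run made earlier | run made earlier |  |
| time |  |  |  | 4.0 min |
| volume of the second phase over the first |  |  |  | 1.0 |

| run | time / min | product / % |
|---|---|---|
| green | 0.250 | 5.2 |
| green | 0.667 | 12.9 |
| green | 1.33 | 22.1 |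
| green | 3.00 | 44.8 |
| teal | 0.833 | 48.9 |
| teal | 1.50 | 73.8 |
| teal | 2.50 | 92.7 |
| teal | 3.00 | 95.8 |
| grey | 0.417 | 7.7 |
| grey | 1.00 | 16.9 |
| grey | 2.00 | 30.7 |
| grey | 3.00 | 41.0 |

(scatter of a reading: 1 percentage point)

- in the second phase: salt in the second phase, spent salt in the second phase; everything else is in the first
- charges count per volume of the first phase; a concentration in a rate is the amount of a species over the volume of its own phase; every rate counts per litre of the first phase
- candidate steps: spent carrier + salt in the second phase <-> fresh carrier + spent salt in the second phase; 2 fresh carrier -> spent catalyst; substrate + fresh carrier -> product + spent carrier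
- the earlier runs hold the two phases in the same ratio of volumes as the flask asked about
- the reaction counts as stopped when no species that holds the substrate changes by six tenths of a point or more over the second half of the time

1. which holds at 4.0 min: what has brought the reaction to rest, or that it has not come to rest (all of the substrate has reacted / the salt in the second phase has run out first / it is still moving / no working catalyst is left / forward and back rates have come level)
2. amount of product at 4.0 min, in percent of the substrate charged
3. amount of product if the flask were left three thousand times as long, in percent of the substrate charged

Each candidate step joins two partners, so I expected the flask, at half the teal charge with equal equivalents and loading, to pass through the teal states at half the pace.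

But did the readings obey this clock? The last green reading stands at 0.750 min on it, just before the first teal reading. I took the logarithm of the substrate remaining in the teal run, which fell at 1.00 min⁻¹ early on, and carried that slope back:

teal product at 0.750 min: 44.5 %; green reading: 44.8 %

The two stood within the scatter. The feed of 8.0 s does not stretch with the clock, but it is short against 4.0 min, so I set it aside.

A straight line between the teal readings on either side of 2.00 min gave 83.2 %. But the teal curve bends, so that line lies under it. The logarithm of the remaining teal substrate fell at 1.00 min⁻¹ before that gap, at 1.28 min⁻¹ across it and at 1.11 min⁻¹ after it. Those slopes, the last resting on a small remainder with its scatter, do not show a first-order decay, and I claimed none. I needed only a bridge across this one gap, so I interpolated in logarithms: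

substrate remaining at 2.00 min: 13.8 %; product: 86.2 %

Beyond 2.00 min the teal run still rose from 92.7 % to 95.8 %, so I called the flask still moving and heading close to full conversion.

The forecast said it is still moving, with 86 % at the asked time and 99.5 % in the long run: “The flask is the teal run at half concentration with the same equivalents, so its time scales by two.”

The flask gave it is still moving, with 85.9 % at the asked time and 100 % in the long run.

    spent carrier + salt in the second phase ⇌ fresh carrier + spent salt in the second phase (K = 0.270, k = 2.96 L mol⁻¹ s⁻¹)
    2 fresh carrier → spent catalyst (k = 12.6 L mol⁻¹ s⁻¹)
    substrate + fresh carrier → product + spent carrier (k = 80.0 L mol⁻¹ s⁻¹)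

At 1.41 min in the flask, substrate used fresh carrier 990 times as fast as the loss to spent catalyst did. At 4.00 min, with the flask at 2.00 min on the teal clock, spent catalyst held 5.68 % of the catalyst and 14.1 % of the substrate remained. Read at 6.0 min, the same flask stands at 3.00 min on the teal clock, where the teal run read 95.8 %; computed, it gave 96.9 %.

The runs are calculated from invented constants; scatter was added.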